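## The problem

The target, (2S,3R,4R)-4-(3-hydroxy-4-methoxyphenyl)-6,7-dimethoxy-2,3-dimethyl-3,4-dihydronaphthalen-1(2H)-one (21), is a 4-aryl-1-tetralone. Ring B (C1–C4, C4a, C8a) carries the ketone at C1, methyl groups at C2 and C3 and ring C at C4, and is fused through C4a–C8a to the 6,7-dimethoxybenzo ring A. The three stereocentres are contiguous, 2,3-trans and 3,4-cis. C2 is α to the ketone, and in the 3,4-cis series the 2,3-trans arrangement (aryl pseudoaxial, both methyl groups equatorial) should be the stable one, so C2 can be left to equilibration. C3 and C4 cannot be corrected once made and must be set together, in absolute and relative terms. C4 is a diarylmethine carbon para to a methoxy group and is open to ionisation and hydride abstraction; the C2 enolate must never meet an alkylating agent. Of the four phenolic oxygens only the one at the 3-position of ring C is free, so it must stay distinguishable from the two on ring A. The feature that invites the key step is ring A: it touches the rest of the molecule only through C4a–C4 and C8a–C1 and is symmetrically substituted at C6 and C7. It can therefore be assembled last from a vinyl group on C4 (C4a, C5), an ethynyl ketone at C1 (C8a, C8) and a symmetric alkyne (C6, C7), with ring B closing in the same event.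

## Retrosynthesis

**21 ⇒ 20 ⇒ 19 (O–benzyl bond; configuration at C2).** The final operation cuts no skeletal bond: the benzyl–oxygen bond of 20 is cleaved by hydrogenolysis. A benzyl ether is chosen for the ring C phenol because it survives organomagnesium, ylide, cationic rhodium, quinone, peroxide and alkoxide chemistry, and its removal cannot disturb C2–C4. Before that, 20 is traced to its C2 epimer mixture 19. Base equilibration is asked to converge on the 2,3-trans isomer, which frees every earlier step from control at C2.

**19 ⇒ 18 ⇒ 17 (aryl C–O bonds at C6 and C7).** The two methyl ethers go back to catechol 18, and its oxygens to the C–B bonds of diboronate 17. A 1,2-dioxygenated alkyne is not a practical reagent, whereas diborylalkyne 15 is a stable, symmetric two-carbon unit. The price is an ipso-oxidation mild enough for an aryl ketone and a catechol, then an O-methylation that leaves C2 alone.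

**17 ⇒ 16 (aromatisation of ring A).** Ring A of 17 is taken back to the cyclohexa-1,3-diene of 16 by adding hydrogen at C4a and C5. This follows from using an alkene as one of the three π-components. It costs one dehydrogenation, but lets the C4 substituent be a vinyl group, which an allylic substitution delivers directly. The forward step must take hydride from the diene and not from C4–H.

**16 ⇒ 14 + 15 (C4a–C8a, C5–C6, C7–C8).** The key cut removes rings A and B together. The neighbouring cuts at C1–C8a or C4–C4a (acylation or alkylation of a preformed dimethoxyaryl ring) would need a C4 centre bearing two similar aryl groups and cationic chemistry next to it. This cut avoids both and leaves 14, an acyclic 1,7-enyne with only two defined stereocentres. The forward reaction must favour crossed cyclotrimerisation over oligomerisation of the terminal ynone, and tolerate two C–B bonds.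

**14 ⇒ 13 ⇒ 11 + 12 (C1–C8a).** The ynone is opened at the carbonyl–alkyne bond to aldehyde 11 and ethynyl Grignard 12, through propargylic alcohol 13. Acylating an acetylide with a carboxylic derivative would first need the aldehyde oxidised and activated, so addition then alcohol oxidation is the shorter path. Both steps are indifferent to C2.

**11 ⇒ 10 ⇒ 8 + 9 (C1–C2) and 8 ⇒ 7 ⇒ 5 + 6 (C2–CH3).** The carbonyl carbon of 5 is the future C2 and needs a methyl group and C1. Methyl Grignard 6 and oxidation give methyl ketone 8 through alcohol 7. Phosphonium salt 9 then adds C1 as enol ether 10, whose hydrolysis gives 11. Building C1–C2 first and methylating a C2 enolate later would be longer. The forward steps must not enolise toward C3, which is α to the carbonyl in 5 and 8.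

**5 ⇒ 3 + 4 (C3–C4) and 3 ⇒ 1 + 2 (C4–vinyl).** C3–C4 is the only bond flanked by both fixed stereocentres. Cutting it gives propanal 4 and racemic aryl vinyl carbinol 3, and asks one dual-catalytic allylation to set both centres; the vinyl group it leaves on C4 is exactly what step 8 consumes. Carbinol 3 comes from aldehyde 1 and vinyl Grignard 2. Auxiliary-based routes to the same pair are longer and are kept as a fallback.

## Roads not taken

**Alternative 1:** Ring B is opened at C1–C8a (aryl ketone by acylation) and both C–CH3 bonds are cut. In the forward key step, enethioate A1 takes a methyl group at C3 by copper-catalysed asymmetric conjugate addition of a methyl Grignard reagent, and the magnesium enolate is C-methylated at C2 to give A2.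
- Merits: all four aryl oxygens are in place from the start; there is no boron-to-oxygen exchange and no aromatisation; the thioester is ready to acylate the more electron-rich dimethoxyaryl ring.
- Weak points: A1 needs a C4 centre carrying two electronically similar aryl groups, which is a hard enantioselective problem moved upstream. The conjugate addition is doubly stereodifferentiating against that centre. The γ-hydrogen of A1 is doubly benzylic and vinylogously acidic, so deconjugation or racemisation threatens under Grignard conditions.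
- Comparison: this road is probably shorter after its key step and avoids an untested cycloaddition. The chosen plan sets against it a C4 centre that differs clearly in its two carbon substituents (aryl versus vinyl), made together with C3 in one catalytic step from 3 and 4, and a C3 methyl group that arrives inside propanal rather than being added to a hindered acceptor.

**Alternative 2:** Ring B is cut at C1–C2 and C3–C4. Irradiation of benzylbenzaldehyde A3 with the chiral butenolide A4 should give, by photoenolisation and endo [4+2] trapping, the all-cis adduct A5.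
- Merits: ring B and its contiguous stereocentres form in one metal-free step; absolute configuration comes from a cheap auxiliary; rings A and C are present with final oxygenation.
- Weak points: the future methyl groups arrive as a lactone carbonyl and an acetal carbon. Each needs reduction and deoxygenation to CH3, the C1 carbinol needs oxidation, and the cis ring fusion leaves C2 to be epimerised. The photochemical step is also harder to scale.
- Comparison: this key step is better in stereochemical economy and in precedent for its stereocontrol. The chosen plan sets against it methyl groups that are methyl groups from the outset (from 4 and 6), so no C–O to C–H reductions, and a five-step, redox-light finish after ring formation.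

**Alternative 3:** Ring B is cut at C4–C4a and C1–C8a, and the C2 methyl group is removed. Under Lewis acid catalysis, arene A6 opens the spirocyclopropane A7 at its benzylic carbon with inversion, and the Meldrum's acid unit acylates the ortho position to give A8. C2 methylation and sulfonate removal follow.
- Merits: very short and convergent; ring A comes from a commodity arene with unambiguous regiochemistry; inversion turns a trans-cyclopropane into the 3,4-cis pair.
- Weak points: A7 must be enantiopure, and asymmetric cyclopropanation with a Meldrum's acid carbene equivalent on a 1,2-disubstituted styrene is not a solved problem. Its benzylic carbon carries a para-methoxyaryl donor, so opening can leak through a benzylic cation and erode C4, which cannot be repaired. Late C2 methylation risks double alkylation.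
- Comparison: this road is shorter by several steps, with closer precedent for each. The chosen plan offers a C4 centre made under catalyst control and never placed beside a developing cation, and a C3/C4 relationship set by two catalysts that can be varied independently.

Key step: step 8

Assumption: in the 3,4-cis series the 2,3-trans ketone (2S) is the more stable C2 epimer, so C2 is carried as a mixture from step 5 and fixed by equilibration in step 12.

Assumption: the (S) antipode of the phosphoramidite–olefin ligand is taken to be the one that gives the 3R centre of 5; the two catalysts of step 2 act independently, so only the ligand antipode is exchanged if the sense proves opposite.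

Assumption: aldehyde 1 (O-benzylisovanillin) is purchased as such.

## Route

Step 1
Reactants: 1 3-(benzyloxy)-4-methoxybenzaldehyde; 2 vinylmagnesium bromide
Product: 3 rac-1-[3-(benzyloxy)-4-methoxyphenyl]prop-2-en-1-ol
Conditions: THF, −78 → 0 °C; aq. NH4Cl
Reagents that add atoms: none
Why: Grignard 1,2-addition to a non-enolisable aryl aldehyde; the racemate is sufficient because ionisation on iridium in step 2 erases the carbinol centre.

Step 2
Reactants: 3 rac-1-[3-(benzyloxy)-4-methoxyphenyl]prop-2-en-1-ol; 4 propanal
Product: 5 (2R,3R)-3-[3-(benzyloxy)-4-methoxyphenyl]-2-methylpent-4-enal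
Conditions: [Ir(cod)Cl]2 (3 mol%), (S)-BINOL-derived N-(5H-dibenzo[b,f]azepin-5-yl)phosphoramidite (12 mol%), (S)-2-{bis[3,5-bis(trifluoromethyl)phenyl](trimethylsilyloxy)methyl}pyrrolidine (15 mol%), (MeO)2P(O)OH (cat.), 4 (3 equiv), ClCH2CH2Cl, 25 °C
Reagents that add atoms: none
Why: Enantioconvergent dual iridium/enamine-catalysed α-allylation of a linear aldehyde with a racemic aryl vinyl carbinol: acid-promoted ionisation of 3 gives an allyl-iridium electrophile whose face is chosen by the phosphoramidite–olefin ligand (C3 of 5, the future C4), attack at the branched terminus being intrinsic to this catalyst. The (S)-diarylprolinol silyl ether shields one face of the (E)-enamine of 4 and should set C2 of 5 (the future C3) as R, in the sense established for this catalyst class.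

Step 3
Reactants: 5 (2R,3R)-3-[3-(benzyloxy)-4-methoxyphenyl]-2-methylpent-4-enal; 6 methylmagnesium bromide
Product: 7 (3R,4R)-4-[3-(benzyloxy)-4-methoxyphenyl]-3-methylhex-5-en-2-ol (both carbinol epimers)
Conditions: THF, −78 °C; aq. NH4Cl
Reagents that add atoms: none
Why: Grignard addition, fast at −78 °C so the α-centre is not enolised; the new carbinol centre is left uncontrolled because step 4 removes it.

Step 4
Reactants: 7 (3R,4R)-4-[3-(benzyloxy)-4-methoxyphenyl]-3-methylhex-5-en-2-ol
Product: 8 (3R,4R)-4-[3-(benzyloxy)-4-methoxyphenyl]-3-methylhex-5-en-2-one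
Conditions: Dess–Martin periodinane, CH2Cl2, 0 °C → rt
Reagents that add atoms: none
Why: Dess–Martin oxidation of a secondary alcohol under near-neutral conditions, which should leave the α-centre (future C3), the vinyl group and the benzyl ether untouched.

Step 5
Reactants: 8 (3R,4R)-4-[3-(benzyloxy)-4-methoxyphenyl]-3-methylhex-5-en-2-one; 9 (methoxymethyl)triphenylphosphonium chloride
Product: 11 (3R,4R)-4-[3-(benzyloxy)-4-methoxyphenyl]-2,3-dimethylhex-5-enal (both C2 epimers), via methyl enol ether 10 (not isolated)
Conditions: 9 (2.5 equiv), KN(SiMe3)2 (2.4 equiv), THF, −78 → 0 °C, then 8, 0 °C → rt; then 2 M aq. HCl, THF, rt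
Reagents that add atoms: water, O
Why: Wittig methoxymethylenation then enol ether hydrolysis, a standard one-carbon homologation of ketones. Keeping the base below the phosphonium salt leaves no free amide, and any enolisation by the ylide should occur at the unhindered methyl side, so C3 should survive. The new C2 centre forms without control and is fixed in step 12.

Step 6
Reactants: 11 (3R,4R)-4-[3-(benzyloxy)-4-methoxyphenyl]-2,3-dimethylhex-5-enal; 12 ethynylmagnesium bromide
Product: 13 (5R,6R)-6-[3-(benzyloxy)-4-methoxyphenyl]-4,5-dimethyloct-7-en-1-yn-3-ol (mixture at C3 and C4)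
Conditions: THF, −78 → 0 °C; aq. NH4Cl
Reagents that add atoms: none
Why: Alkynyl Grignard addition to an aldehyde; the carbinol centre is removed in step 7 and the adjacent centre is the freely equilibrating future C2.

Step 7
Reactants: 13 (5R,6R)-6-[3-(benzyloxy)-4-methoxyphenyl]-4,5-dimethyloct-7-en-1-yn-3-ol
Product: 14 (5R,6R)-6-[3-(benzyloxy)-4-methoxyphenyl]-4,5-dimethyloct-7-en-1-yn-3-one (both C4 epimers)
Conditions: Dess–Martin periodinane, CH2Cl2, 0 °C → rt; used without storage
Reagents that add atoms: none
Why: Dess–Martin oxidation of a propargylic alcohol to the terminal ynone under non-nucleophilic conditions, so the Michael-accepting alkyne is not attacked.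

Step 8
Reactants: 14 (5R,6R)-6-[3-(benzyloxy)-4-methoxyphenyl]-4,5-dimethyloct-7-en-1-yn-3-one; 15 1,2-bis(4,4,5,5-tetramethyl-1,3,2-dioxaborolan-2-yl)ethyne
Product: 16 (3R,4S)-4-[3-(benzyloxy)-4-methoxyphenyl]-2,3-dimethyl-6,7-bis(4,4,5,5-tetramethyl-1,3,2-dioxaborolan-2-yl)-3,4,4a,5-tetrahydronaphthalen-1(2H)-one (C2 and C4a epimers; C3 and C4 spatially as in 14)
Conditions: [Rh(cod)2]BF4 (10 mol%), rac-BINAP (10 mol%), H2 then Ar purge (catalyst activation), 15 (2.5 equiv), 14 added over 4 h, ClCH2CH2Cl, rt → 60 °C
Reagents that add atoms: none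
Why: After removal of cod by hydrogenation, the cationic monovalent rhodium–BINAP fragment binds the ynone alkyne and the C4 vinyl group of 14 and couples them oxidatively to a rhodacyclopentene, which forms C4a–C8a and closes the six-membered ring B by exo-type closure across the four-atom C1–C4 tether. Insertion of 15 into a Rh–C bond and C–C reductive elimination then form C7–C8 and C5–C6 and close ring A as a cyclohexa-1,3-diene (C6=C7, C8=C8a), releasing the catalyst; if the ynone alkyne couples with 15 first, intramolecular insertion of the tethered vinyl group leads to the same skeleton. The closest known reaction type is the cationic rhodium/bisphosphine-catalysed intermolecular [2+2+2] cycloaddition of tethered enynes with alkynes to fused cyclohexadienes, together with metal-catalysed cyclotrimerisations that incorporate alkynylboronates and 15; pairing a terminal ynone-enyne with 15 is untested. Regiochemistry needs no control, because the tether fixes the C4a–C8a junction and 15 is symmetric. The one new stereocentre, C4a, forms under the influence of C4 and the ligand but is left uncontrolled, since step 9 removes it; C3 and C4 take no part and C2 stays a mixture. The selectivity that matters is crossed over homo-cyclotrimerisation: slow addition of 14 to excess 15 keeps the ynone concentration low, the bulk of 15 prevents its own trimerisation, and the vinyl group has no exocyclic allylic hydrogen on the metal-bound carbon, which closes the Alder-ene cycloisomerisation channel. rac-BINAP supplies both catalyst antipodes, so the better-matched one carries the enantiopure substrate, and purging hydrogen after activation avoids rhodium hydride isomerisation of the vinyl group.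

Step 9
Reactants: 16 (3R,4S)-4-[3-(benzyloxy)-4-methoxyphenyl]-2,3-dimethyl-6,7-bis(4,4,5,5-tetramethyl-1,3,2-dioxaborolan-2-yl)-3,4,4a,5-tetrahydronaphthalen-1(2H)-one
Product: 17 (3R,4R)-4-[3-(benzyloxy)-4-methoxyphenyl]-2,3-dimethyl-6,7-bis(4,4,5,5-tetramethyl-1,3,2-dioxaborolan-2-yl)-3,4-dihydronaphthalen-1(2H)-one (both C2 epimers)
Conditions: DDQ (1.05 equiv), toluene, 0 °C → rt
Reagents that add atoms: none
Why: Quinone dehydrogenation of a cyclohexa-1,3-diene to the arene (hydride abstraction from C5 or C4a, then proton loss), driven by aromatisation and tolerated by aryl and alkenyl pinacol boronates. One equivalent at low temperature is used so the slower hydride abstraction from the diarylmethine C4–H should not compete; all diene isomers and both C4a epimers converge on 17.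

Step 10
Reactants: 17 (3R,4R)-4-[3-(benzyloxy)-4-methoxyphenyl]-2,3-dimethyl-6,7-bis(4,4,5,5-tetramethyl-1,3,2-dioxaborolan-2-yl)-3,4-dihydronaphthalen-1(2H)-one
Product: 18 (3R,4R)-4-[3-(benzyloxy)-4-methoxyphenyl]-6,7-dihydroxy-2,3-dimethyl-3,4-dihydronaphthalen-1(2H)-one (both C2 epimers)
Conditions: NaBO3·4H2O (6 equiv), THF/H2O (1:1), 0 °C → rt, Ar; aq. NH4Cl; used directly
Reagents that add atoms: sodium perborate tetrahydrate, [Na+].[O-]OB=O.O.O.O.O
Why: Perborate ipso-oxidation of arylboronic esters (peroxide addition to boron, 1,2-aryl shift, hydrolysis), which places oxygen exactly at C6 and C7. The mild, weakly basic oxidant is chosen over alkaline peroxide to spare the aryl ketone and the catechol.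

Step 11
Reactants: 18 (3R,4R)-4-[3-(benzyloxy)-4-methoxyphenyl]-6,7-dihydroxy-2,3-dimethyl-3,4-dihydronaphthalen-1(2H)-one
Product: 19 (3R,4R)-4-[3-(benzyloxy)-4-methoxyphenyl]-6,7-dimethoxy-2,3-dimethyl-3,4-dihydronaphthalen-1(2H)-one (both C2 epimers)
Conditions: MeI (4 equiv), K2CO3 (4 equiv), acetone, 40 °C
Reagents that add atoms: iodomethane, CI
Why: Williamson O-methylation of both phenols; K2CO3 deprotonates the phenols but not the ketone α-position to any useful extent, so C-methylation at C2 is not expected, and the ring C oxygen stays masked as its benzyl ether.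

Step 12
Reactants: 19 (3R,4R)-4-[3-(benzyloxy)-4-methoxyphenyl]-6,7-dimethoxy-2,3-dimethyl-3,4-dihydronaphthalen-1(2H)-one
Product: 20 (2S,3R,4R)-4-[3-(benzyloxy)-4-methoxyphenyl]-6,7-dimethoxy-2,3-dimethyl-3,4-dihydronaphthalen-1(2H)-one
Conditions: NaOMe (0.5 equiv), MeOH/THF, 50 °C, Ar
Reagents that add atoms: none
Why: Base-mediated epimerisation through the ketone enolate with no electrophile present. C2 is set thermodynamically: with the C4 aryl group pseudoaxial and the C3 methyl equatorial, the 2,3-trans epimer has its C2 methyl equatorial, whereas the cis epimer would hold it 1,3-diaxial to the aryl group; C3 and C4 are not acidic under these conditions.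

Step 13
Reactants: 20 (2S,3R,4R)-4-[3-(benzyloxy)-4-methoxyphenyl]-6,7-dimethoxy-2,3-dimethyl-3,4-dihydronaphthalen-1(2H)-one
Product: 21 (2S,3R,4R)-4-(3-hydroxy-4-methoxyphenyl)-6,7-dimethoxy-2,3-dimethyl-3,4-dihydronaphthalen-1(2H)-one
Conditions: H2 (1 atm), Pd/C (10 wt%), EtOAc, rt
Reagents that add atoms: none
Why: Hydrogenolysis of a benzyl aryl ether under neutral conditions; the donor-substituted aryl ketone should resist reduction at one atmosphere and no stereocentre is touched.

## Compound list

1 | 3-(benzyloxy)-4-methoxybenzaldehyde | COc1ccc(C=O)cc1OCc1ccccc1 | starting material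
2 | vinylmagnesium bromide | C=C[Mg]Br | starting material
3 | rac-1-[3-(benzyloxy)-4-methoxyphenyl]prop-2-en-1-ol | C=CC(O)c1ccc(OC)c(OCc2ccccc2)c1 | intermediate
4 | propanal | CCC=O | starting material
5 | (2R,3R)-3-[3-(benzyloxy)-4-methoxyphenyl]-2-methylpent-4-enal | O=C[C@H](C)[C@@H](C=C)c1ccc(OC)c(OCc2ccccc2)c1 | intermediate
6 | methylmagnesium bromide | C[Mg]Br | starting material
7 | (3R,4R)-4-[3-(benzyloxy)-4-methoxyphenyl]-3-methylhex-5-en-2-ol (both C2 epimers) | CC(O)[C@H](C)[C@@H](C=C)c1ccc(OC)c(OCc2ccccc2)c1 | intermediate
8 | (3R,4R)-4-[3-(benzyloxy)-4-methoxyphenyl]-3-methylhex-5-en-2-one | CC(=O)[C@H](C)[C@@H](C=C)c1ccc(OC)c(OCc2ccccc2)c1 | intermediate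
9 | (methoxymethyl)triphenylphosphonium chloride | COC[P+](c1ccccc1)(c1ccccc1)c1ccccc1.[Cl-] | starting material
10 | (3R,4R)-4-[3-(benzyloxy)-4-methoxyphenyl]-1-methoxy-2,3-dimethylhexa-1,5-diene (E/Z mixture; not isolated) | COC=C(C)[C@H](C)[C@@H](C=C)c1ccc(OC)c(OCc2ccccc2)c1 | intermediate
11 | (3R,4R)-4-[3-(benzyloxy)-4-methoxyphenyl]-2,3-dimethylhex-5-enal (both C2 epimers) | O=CC(C)[C@H](C)[C@@H](C=C)c1ccc(OC)c(OCc2ccccc2)c1 | intermediate
12 | ethynylmagnesium bromide | C#C[Mg]Br | starting material
13 | (5R,6R)-6-[3-(benzyloxy)-4-methoxyphenyl]-4,5-dimethyloct-7-en-1-yn-3-ol (mixture at C3 and C4) | C#CC(O)C(C)[C@H](C)[C@@H](C=C)c1ccc(OC)c(OCc2ccccc2)c1 | intermediate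
14 | (5R,6R)-6-[3-(benzyloxy)-4-methoxyphenyl]-4,5-dimethyloct-7-en-1-yn-3-one (both C4 epimers) | C#CC(=O)C(C)[C@H](C)[C@@H](C=C)c1ccc(OC)c(OCc2ccccc2)c1 | intermediate
15 | 1,2-bis(4,4,5,5-tetramethyl-1,3,2-dioxaborolan-2-yl)ethyne | CC1(C)OB(OC1(C)C)C#CB1OC(C)(C)C(C)(C)O1 | starting material
16 | (3R,4S)-4-[3-(benzyloxy)-4-methoxyphenyl]-2,3-dimethyl-6,7-bis(4,4,5,5-tetramethyl-1,3,2-dioxaborolan-2-yl)-3,4,4a,5-tetrahydronaphthalen-1(2H)-one (C2 and C4a epimers) | COc1ccc([C@@H]2C3CC(B4OC(C)(C)C(C)(C)O4)=C(B4OC(C)(C)C(C)(C)O4)C=C3C(=O)C(C)[C@@H]2C)cc1OCc1ccccc1 | intermediate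
17 | (3R,4R)-4-[3-(benzyloxy)-4-methoxyphenyl]-2,3-dimethyl-6,7-bis(4,4,5,5-tetramethyl-1,3,2-dioxaborolan-2-yl)-3,4-dihydronaphthalen-1(2H)-one (both C2 epimers) | COc1ccc([C@@H]2c3cc(B4OC(C)(C)C(C)(C)O4)c(B4OC(C)(C)C(C)(C)O4)cc3C(=O)C(C)[C@@H]2C)cc1OCc1ccccc1 | intermediate
18 | (3R,4R)-4-[3-(benzyloxy)-4-methoxyphenyl]-6,7-dihydroxy-2,3-dimethyl-3,4-dihydronaphthalen-1(2H)-one (both C2 epimers) | COc1ccc([C@@H]2c3cc(O)c(O)cc3C(=O)C(C)[C@@H]2C)cc1OCc1ccccc1 | intermediate
19 | (3R,4R)-4-[3-(benzyloxy)-4-methoxyphenyl]-6,7-dimethoxy-2,3-dimethyl-3,4-dihydronaphthalen-1(2H)-one (both C2 epimers) | COc1ccc([C@@H]2c3cc(OC)c(OC)cc3C(=O)C(C)[C@@H]2C)cc1OCc1ccccc1 | intermediate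
20 | (2S,3R,4R)-4-[3-(benzyloxy)-4-methoxyphenyl]-6,7-dimethoxy-2,3-dimethyl-3,4-dihydronaphthalen-1(2H)-one | COc1ccc([C@@H]2c3cc(OC)c(OC)cc3C(=O)[C@@H](C)[C@@H]2C)cc1OCc1ccccc1 | intermediate
21 | (2S,3R,4R)-4-(3-hydroxy-4-methoxyphenyl)-6,7-dimethoxy-2,3-dimethyl-3,4-dihydronaphthalen-1(2H)-one | COc1ccc([C@@H]2c3cc(OC)c(OC)cc3C(=O)[C@@H](C)[C@@H]2C)cc1O | target

## Step count and risk

Total: 13 steps. Longest linear sequence: 13 steps (1 → 21); the other building blocks (2, 4, 6, 9, 12, 15) are purchased.

**Step 8 (key step).** The most likely failure is loss of the terminal ynone to self-oligomerisation or homo-cyclotrimerisation before the hindered, weakly coordinating diborylalkyne is incorporated. Both partners are electron-poor, and forming a six-membered ring through the tether is slower than the five-membered closures of the closest precedents. The fallback runs the cycloaddition at the alcohol oxidation level, where the alkyne is neither a Michael acceptor nor activated toward self-coupling. It sets out from 13, which is combined with 15 under the same rhodium catalyst to give the diene alcohol (3R,4S)-4-[3-(benzyloxy)-4-methoxyphenyl]-2,3-dimethyl-6,7-bis(pinacolboryl)-1,2,3,4,4a,5-hexahydronaphthalen-1-ol F1. DDQ dehydrogenation then gives the aromatic alcohol (3R,4R)-4-[3-(benzyloxy)-4-methoxyphenyl]-2,3-dimethyl-6,7-bis(pinacolboryl)-1,2,3,4-tetrahydronaphthalen-1-ol F2. Dess–Martin oxidation of the benzylic alcohol returns to the route at 17.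

**Step 2.** The risk is erosion of diastereo- and enantiopurity, through enolisation of the α-branched aldehyde product under the acidic promoter or competing self-aldol of propanal. The sense of induction by the ligand is also assumed rather than secured. The fallback uses auxiliary control and sets out from 1:
- Horner–Wadsworth–Emmons reaction of 1 with diethyl {2-oxo-2-[(4R)-2-oxo-4-phenyl-1,3-oxazolidin-3-yl]ethyl}phosphonate (LiCl, iPr2NEt, MeCN) gives the enoyl imide (4R)-3-{(2E)-3-[3-(benzyloxy)-4-methoxyphenyl]prop-2-enoyl}-4-phenyl-1,3-oxazolidin-2-one F3.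
- Conjugate addition of 2 with CuBr·SMe2 to the chelated s-cis imide, anti to the phenyl group, gives (4R)-3-{(3S)-3-[3-(benzyloxy)-4-methoxyphenyl]pent-4-enoyl}-4-phenyl-1,3-oxazolidin-2-one F4.
- Methylation of the sodium (Z)-enolate (NaN(SiMe3)2, MeI, −78 °C), again anti to the phenyl group, gives (4R)-3-{(2R,3R)-3-[3-(benzyloxy)-4-methoxyphenyl]-2-methylpent-4-enoyl}-4-phenyl-1,3-oxazolidin-2-one F5.
- LiBH4 reduction releases the auxiliary and gives (2R,3R)-3-[3-(benzyloxy)-4-methoxyphenyl]-2-methylpent-4-en-1-ol F6.
- Dess–Martin oxidation returns to the route at 5.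

**Step 5.** The risk is partial epimerisation at C3, or stalled conversion, through enolisation of the hindered α-branched ketone by the basic ylide. The fallback avoids carbonyl olefination and sets out from 8:
- Condensation with 2,4,6-triisopropylbenzenesulfonyl hydrazide gives the hydrazone N′-{(3R,4R)-4-[3-(benzyloxy)-4-methoxyphenyl]-3-methylhex-5-en-2-ylidene}-2,4,6-tri(propan-2-yl)benzenesulfonohydrazide F7.
- Shapiro reaction (n-BuLi, THF, −78 → 0 °C), with deprotonation on the methyl side, and trapping of the vinyllithium with DMF gives the enal (3R,4R)-4-[3-(benzyloxy)-4-methoxyphenyl]-3-methyl-2-methylidenehex-5-enal F8.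
- Conjugate reduction with [(Ph3P)CuH]6, which leaves the isolated vinyl group alone, returns to the route at 11.

**Step 10.** The risk is over-oxidation: Dakin-type Baeyer–Villiger cleavage once the C6 hydroxyl para to the ketone is unveiled, or oxidation of the catechol to the ortho-quinone during basic work-up. The fallback avoids the free catechol. It sets out from 17 and converts both C–B bonds directly into C–OMe bonds by copper-mediated oxidative Chan–Lam methoxylation (Cu(OAc)2, DMAP, MeOH, molecular sieves, O2). It returns to the route at 19 and makes no compound outside the list (entry F0).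

## Further compounds

F1 | step 8 | (3R,4S)-4-[3-(benzyloxy)-4-methoxyphenyl]-2,3-dimethyl-6,7-bis(4,4,5,5-tetramethyl-1,3,2-dioxaborolan-2-yl)-1,2,3,4,4a,5-hexahydronaphthalen-1-ol (mixture at C1, C2, C4a) | COc1ccc([C@@H]2C3CC(B4OC(C)(C)C(C)(C)O4)=C(B4OC(C)(C)C(C)(C)O4)C=C3C(O)C(C)[C@@H]2C)cc1OCc1ccccc1
F2 | step 8 | (3R,4R)-4-[3-(benzyloxy)-4-methoxyphenyl]-2,3-dimethyl-6,7-bis(4,4,5,5-tetramethyl-1,3,2-dioxaborolan-2-yl)-1,2,3,4-tetrahydronaphthalen-1-ol (mixture at C1, C2) | COc1ccc([C@@H]2c3cc(B4OC(C)(C)C(C)(C)O4)c(B4OC(C)(C)C(C)(C)O4)cc3C(O)C(C)[C@@H]2C)cc1OCc1ccccc1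
F3 | step 2 | (4R)-3-{(2E)-3-[3-(benzyloxy)-4-methoxyphenyl]prop-2-enoyl}-4-phenyl-1,3-oxazolidin-2-one | COc1ccc(/C=C/C(=O)N2C(=O)OC[C@H]2c3ccccc3)cc1OCc1ccccc1
F4 | step 2 | (4R)-3-{(3S)-3-[3-(benzyloxy)-4-methoxyphenyl]pent-4-enoyl}-4-phenyl-1,3-oxazolidin-2-one | O=C(C[C@@H](C=C)c1ccc(OC)c(OCc2ccccc2)c1)N1C(=O)OC[C@H]1c1ccccc1
F5 | step 2 | (4R)-3-{(2R,3R)-3-[3-(benzyloxy)-4-methoxyphenyl]-2-methylpent-4-enoyl}-4-phenyl-1,3-oxazolidin-2-one | O=C([C@H](C)[C@@H](C=C)c1ccc(OC)c(OCc2ccccc2)c1)N1C(=O)OC[C@H]1c1ccccc1
F6 | step 2 | (2R,3R)-3-[3-(benzyloxy)-4-methoxyphenyl]-2-methylpent-4-en-1-ol | OC[C@H](C)[C@@H](C=C)c1ccc(OC)c(OCc2ccccc2)c1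
F7 | step 5 | N′-{(3R,4R)-4-[3-(benzyloxy)-4-methoxyphenyl]-3-methylhex-5-en-2-ylidene}-2,4,6-tri(propan-2-yl)benzenesulfonohydrazide | CC(=NNS(=O)(=O)c1c(C(C)C)cc(C(C)C)cc1C(C)C)[C@H](C)[C@@H](C=C)c1ccc(OC)c(OCc2ccccc2)c1
F8 | step 5 | (3R,4R)-4-[3-(benzyloxy)-4-methoxyphenyl]-3-methyl-2-methylidenehex-5-enal | O=CC(=C)[C@H](C)[C@@H](C=C)c1ccc(OC)c(OCc2ccccc2)c1
F0 | step 10 | none | none
A1 | alternative 1 | S-ethyl (2E)-4-(3,4-dimethoxyphenyl)-4-[4-methoxy-3-(tosyloxy)phenyl]but-2-enethioate, single C4 enantiomer | CCSC(=O)/C=C/[C@@H](c1ccc(OC)c(OC)c1)c1ccc(OC)c(OS(=O)(=O)c2ccc(C)cc2)c1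
A2 | alternative 1 | S-ethyl 4-(3,4-dimethoxyphenyl)-4-[4-methoxy-3-(tosyloxy)phenyl]-2,3-dimethylbutanethioate, C2–C4 as in the target | CCSC(=O)[C@@H](C)[C@H](C)[C@@H](c1ccc(OC)c(OC)c1)c1ccc(OC)c(OS(=O)(=O)c2ccc(C)cc2)c1
A3 | alternative 2 | 2-{[3-(benzyloxy)-4-methoxyphenyl]methyl}-4,5-dimethoxybenzaldehyde | COc1ccc(Cc2cc(OC)c(OC)cc2C=O)cc1OCc1ccccc1
A4 | alternative 2 | (5R)-5-{[(1R,2S,5R)-5-methyl-2-(propan-2-yl)cyclohexyl]oxy}furan-2(5H)-one | O=C1O[C@@H](O[C@@H]2C[C@H](C)CC[C@H]2C(C)C)C=C1
A5 | alternative 2 | all-cis 1-hydroxy-4-[3-(benzyloxy)-4-methoxyphenyl]-6,7-dimethoxytetralin fused at C2–C3 to the menthyloxy butyrolactone | COc1ccc([C@@H]2c3cc(OC)c(OC)cc3[C@H](O)[C@@H]4C(=O)O[C@@H](O[C@@H]5C[C@H](C)CC[C@H]5C(C)C)[C@H]24)cc1OCc1ccccc1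
A6 | alternative 3 | 1,2-dimethoxybenzene | COc1ccccc1OC
A7 | alternative 3 | trans-1-[4-methoxy-3-(tosyloxy)phenyl]-2,6,6-trimethyl-5,7-dioxaspiro[2.5]octane-4,8-dione, single enantiomer | CC1(C)OC(=O)C2(C(=O)O1)[C@H](C)[C@H]2c1ccc(OC)c(OS(=O)(=O)c2ccc(C)cc2)c1
A8 | alternative 3 | cis-4-[4-methoxy-3-(tosyloxy)phenyl]-6,7-dimethoxy-3-methyl-3,4-dihydronaphthalen-1(2H)-one | COc1ccc([C@@H]2c3cc(OC)c(OC)cc3C(=O)C[C@@H]2C)cc1OS(=O)(=O)c1ccc(C)cc1
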